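**Retrosynthetic overview**
1. Target 19 comes from oxidation of an 8β-hydroxyl, with the C9 senecioate and C3 angelate already in place on a 7β-isopropenyl cis-decalin; the C8 oxygen derives from the C8=C9 enol ether of a C9 ketone.
2. The isopropenyl group is unmasked from a gem-dimethylcyclopropane: the C9 ketone lets the C8–C11 bond be cut, leaving C7 untouched.
3. Ring A (C1–C5, C10) is disconnected at C4–C5 and C1–C10: a [4+2] reaction between silyloxydiene 4 (from ethyl vinyl ketone) and carenone 2 (from (+)-3-carene), anti to the cyclopropane.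
4. Feature used: on ring B (C5–C10) the quaternary methyl carbon C5 and the isopropenyl-bearing C7 are 1,3 to each other, with C8 and C9 oxidised; this is the carbon pattern and the C7 configuration of 3-carene once its cyclopropane bond (here C8–C11) is broken.
5. Ring order: ring B with its cyclopropane from the chiral pool, then ring A by the cycloaddition, then opening of the cyclopropane.

Key step: step 3

Remark: eremophilane numbering is used (C14 = methyl on C5, C15 = methyl on C4, C11–C13 = side chain on C7); β is the face of C14; "8,11-cyclo" means the extra C8–C11 bond of the cyclopropane C7–C8–C11. Cycloadduct 5 is drawn as the 4α-methyl epimer that an endo transition state gives; any 4β epimer formed converges in step 4.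

Step 1
Reactants: 1 (+)-3-carene
Product: 2 (1S,6R)-car-3-en-5-one (carane numbering)
Conditions: t-BuOOH, CrO3 (cat.), CH2Cl2, rt
Reagents that add atoms: tert-butyl hydroperoxide, CC(C)(C)OO
Why: Chromium-catalysed allylic oxidation should convert the C5 methylene (carane numbering), which is allylic and adjacent to the cyclopropane, into the conjugated ketone without touching the two cyclopropane stereocentres.

Step 2
Reactants: 3 ethyl vinyl ketone
Product: 4 (Z)-3-(tert-butyldimethylsilyloxy)penta-1,3-diene
Conditions: TBSOTf, Et3N, Et2O, 0 °C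
Reagents that add atoms: tert-butyldimethylsilyl triflate, CC(C)(C)[Si](C)(C)OS(=O)(=O)C(F)(F)F
Why: Soft enolisation and O-silylation of the ethyl ketone with silyl triflate and amine should give the Z silyl dienol ether, in which the methyl group lies outside the s-cis diene.

Step 3
Reactants: 2 (1S,6R)-car-3-en-5-one; 4 (Z)-3-(tert-butyldimethylsilyloxy)penta-1,3-diene
Product: 5 3-(tert-butyldimethylsilyloxy)-8,11-cycloeremophil-2-en-9-one, 4α-methyl epimer (C14 β, H10 β, cyclopropane on the β face)
Conditions: 4 (2 equiv), Tf2NH (10 mol %), CH2Cl2, −78 → −40 °C; pyridine quench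
Reagents that add atoms: none
Why: Silyl triflimide, formed in situ from triflimide and a little 4, silylates the carbonyl oxygen of 2, the nucleophilic diene terminus C4 attacks the β-carbon C5, and C10 closes on C1 while the silyl group stays on the C3 oxygen. The closest known reaction type is the silyl-triflimide or mixed-aluminium Lewis-acid Diels–Alder reaction of 2-silyloxydienes with β,β-disubstituted cyclohex-2-enones, which joins a quaternary to a tertiary carbon. Ring A is closed by a [4+2] cycloaddition, concerted but asynchronous, or at the stepwise limit a Mukaiyama–Michael addition followed by a 6-endo-trig Michael closure. C5 and C10 are set by approach of the diene to the α face, because the endo methyl of the gem-dimethylcyclopropane covers the β face, and suprafacial addition to the ring alkene makes the fusion cis (C14 and H10 both β). C4 is set by the endo orientation, which places C15 trans to C14 (4α); this centre is not relied on, since step 4 equilibrates it. The step needs α-face selectivity, secured by the cyclopropane, and the regiochemistry C4 to C5 and C1 to C10, secured by the C3 silyloxy group that makes C4 the nucleophilic end of the diene.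

Step 4
Reactants: 5 cycloadduct silyl enol ether
Product: 7 8,11-cycloeremophilane-3,9-dione (4β-methyl), via 4-epi-dione 6 (not isolated)
Conditions: K2CO3, MeOH–THF, rt
Reagents that add atoms: none
Why: Methanolysis of the silyl enol ether frees the C3 ketone, and enolisation toward C4 should move the axial 4α-methyl (syn-axial to C9) into the equatorial 4β position, while the cis fusion at C10 stays because a trans fusion would force C14 axial under the cyclopropane methyl.

Step 5
Reactants: 7 8,11-cycloeremophilane-3,9-dione
Product: 8 3α-hydroxy-8,11-cycloeremophilan-9-one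
Conditions: Al(Oi-Pr)3 (3 equiv), i-PrOH–PhMe, reflux, acetone kept in the flask until the C3 epimer ratio is constant
Reagents that add atoms: none
Why: A Meerwein–Ponndorf–Verley reduction run under equilibrating conditions should settle C3 as the equatorial 3α-alkoxide (trans to the equatorial C15 and free of the syn-axial contact with C14), while the C9 carbonyl, flanked by C10 and the cyclopropane and conjugated with it, should react far more slowly.

Step 6
Reactants: 8 3α-hydroxy-8,11-cycloeremophilan-9-one
Product: 10 3α-hydroxyeremophil-11-en-9-one (7β-isopropenyl), via 11-chloro ketol 9 (not isolated)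
Conditions: HCl (g), CH2Cl2, 0 °C; evaporate; neutral Al2O3, hexane, rt
Reagents that add atoms: none
Why: Acid-promoted homoconjugate opening of the cyclopropyl ketone breaks the C8–C11 bond that overlaps with the carbonyl π system, chloride captures the tertiary C11 cation, and dehydrochlorination on alumina at a methyl group should unveil the isopropenyl group with C7 untouched.

Step 7
Reactants: 10 3α-hydroxyeremophil-11-en-9-one
Product: 11 3α-angeloyloxyeremophil-11-en-9-one
Conditions: angelic acid, 2,4,6-Cl3C6H2COCl, Et3N, PhMe, rt; then 10, 80 °C (no DMAP)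
Reagents that add atoms: angelic acid, C/C=C(/C)C(=O)O
Why: Yamaguchi-type esterification through the mixed anhydride acylates the equatorial alcohol without a nucleophilic catalyst, which should keep the Z geometry of the angelate.

Step 8
Reactants: 11 3α-angeloyloxyeremophil-11-en-9-one
Product: 13 3α-angeloyloxy-9-(triethylsilyloxy)eremophila-8,11-diene, via potassium enolate 12 (not isolated)
Conditions: KHMDS (1.05 equiv), THF, −78 °C; then Et3SiCl
Reagents that add atoms: chlorotriethylsilane, CC[Si](Cl)(CC)CC
Why: Kinetic deprotonation by the hindered amide base should occur at the C8 methylene and not at the C10 methine, and the ketone is several pKa units more acidic than the γ-CH of the angelate, so O-silylation gives the C8=C9 enol ether.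

Step 9
Reactants: 13 C8=C9 triethylsilyl enol ether
Product: 15 3α-angeloyloxy-8β-(triethylsilyloxy)eremophil-11-en-9-one, via silyloxy epoxide 14 (not isolated)
Conditions: m-CPBA (1.0 equiv), CH2Cl2, −20 → 0 °C
Reagents that add atoms: m-chloroperbenzoic acid, O=C(OO)c1cccc(Cl)c1
Why: In this Rubottom oxidation the electron-rich enol ether should be epoxidised in preference to the isopropenyl and enoate alkenes, from the convex β face of the cis-decalin, and 1,4-silyl migration opens the epoxide to the axial 8β-silyloxy ketone.

Step 10
Reactants: 15 8β-silyloxy 9-ketone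
Product: 16 3α-angeloyloxy-8β-(triethylsilyloxy)eremophil-11-en-9β-ol
Conditions: NaBH4, CeCl3·7H2O, MeOH, −78 → −40 °C
Reagents that add atoms: none
Why: In this Luche-type reduction hydride should add anti to the axial 8β-silyloxy group (polar Felkin–Anh, with the β-face path blocked by that group), that is from the α face, giving the equatorial 9β-alcohol and leaving both the ester and the alkenes intact.

Step 11
Reactants: 16 9β-alcohol
Product: 17 3α-angeloyloxy-9β-senecioyloxy-8β-(triethylsilyloxy)eremophil-11-ene
Conditions: Me2C=CHCOCl, pyridine, DMAP (cat.), CH2Cl2, 0 °C → rt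
Reagents that add atoms: 3-methylbut-2-enoyl chloride, CC(C)=CC(=O)Cl
Why: DMAP-catalysed acylation of the equatorial alcohol, with pyridine rather than a stronger amine so that ketene formation and deconjugation of the senecioyl group are avoided, creates no new stereocentre.

Step 12
Reactants: 17 silyl ether diester
Product: 18 3α-angeloyloxy-9β-senecioyloxyeremophil-11-en-8β-ol
Conditions: HF·pyridine, THF–pyridine, 0 °C
Reagents that add atoms: none
Why: Fluoride-mediated cleavage of the triethylsilyl ether under buffered acidic conditions should free the 8β-alcohol without acyl migration from O9 or isomerisation of the enoates.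

Step 13
Reactants: 18 8β-alcohol
Product: 19 3α-angeloyloxy-9β-senecioyloxyeremophil-11-en-8-one (CNP0375730.2)
Conditions: Dess–Martin periodinane, NaHCO3, CH2Cl2, 0 °C → rt
Reagents that add atoms: none
Why: Dess–Martin oxidation under buffered, near-neutral conditions should give the C8 ketone without epimerising C7 or C9 and without moving the isopropenyl double bond into conjugation.

**Compound list**
1 | (+)-3-carene, (1S,6R)-3,7,7-trimethylbicyclo[4.1.0]hept-3-ene | CC1=CC[C@@H]2[C@H](C1)C2(C)C | starting material
2 | (1S,6R)-car-3-en-5-one | CC1=CC(=O)[C@@H]2[C@H](C1)C2(C)C | intermediate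
3 | ethyl vinyl ketone (pent-1-en-3-one) | C=CC(=O)CC | starting material
4 | (Z)-3-(tert-butyldimethylsilyloxy)penta-1,3-diene | C/C=C(\O[Si](C)(C)C(C)(C)C)C=C | intermediate
5 | 3-(tert-butyldimethylsilyloxy)-8,11-cycloeremophil-2-en-9-one, 4α-methyl, 5β-methyl, 10β-H, β-cyclopropane | C[C@@H]1C(O[Si](C)(C)C(C)(C)C)=CC[C@@H]2C(=O)[C@@H]3[C@H](C[C@]12C)C3(C)C | intermediate
6 | 4α-methyl-8,11-cycloeremophilane-3,9-dione (4-epi-dione, not isolated) | C[C@@H]1C(=O)CC[C@@H]2C(=O)[C@@H]3[C@H](C[C@]12C)C3(C)C | intermediate
7 | 8,11-cycloeremophilane-3,9-dione, 4β,5β-dimethyl, 10β-H, β-cyclopropane | C[C@H]1C(=O)CC[C@@H]2C(=O)[C@@H]3[C@H](C[C@]12C)C3(C)C | intermediate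
8 | 3α-hydroxy-8,11-cycloeremophilan-9-one | C[C@H]1[C@H](O)CC[C@@H]2C(=O)[C@@H]3[C@H](C[C@]12C)C3(C)C | intermediate
9 | 11-chloro-3α-hydroxyeremophilan-9-one (not isolated) | C[C@H]1[C@H](O)CC[C@@H]2C(=O)C[C@H](C[C@]12C)C(C)(C)Cl | intermediate
10 | 3α-hydroxyeremophil-11-en-9-one, 7β-isopropenyl, 10β-H | C[C@H]1[C@H](O)CC[C@@H]2C(=O)C[C@H](C[C@]12C)C(C)=C | intermediate
11 | 3α-angeloyloxyeremophil-11-en-9-one | C[C@H]1[C@H](OC(=O)/C(C)=C\C)CC[C@@H]2C(=O)C[C@H](C[C@]12C)C(C)=C | intermediate
12 | potassium C8=C9 enolate of 11 (not isolated) | C[C@H]1[C@H](OC(=O)/C(C)=C\C)CC[C@@H]2C([O-])=C[C@H](C[C@]12C)C(C)=C.[K+] | intermediate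
13 | 3α-angeloyloxy-9-(triethylsilyloxy)eremophila-8,11-diene | C[C@H]1[C@H](OC(=O)/C(C)=C\C)CC[C@@H]2C(O[Si](CC)(CC)CC)=C[C@H](C[C@]12C)C(C)=C | intermediate
14 | 3α-angeloyloxy-8β,9β-epoxy-9α-(triethylsilyloxy)eremophil-11-ene (not isolated) | C[C@H]1[C@H](OC(=O)/C(C)=C\C)CC[C@@H]2[C@@]3(O[Si](CC)(CC)CC)O[C@H]3[C@H](C[C@]12C)C(C)=C | intermediate
15 | 3α-angeloyloxy-8β-(triethylsilyloxy)eremophil-11-en-9-one | C[C@H]1[C@H](OC(=O)/C(C)=C\C)CC[C@@H]2C(=O)[C@@H](O[Si](CC)(CC)CC)[C@H](C[C@]12C)C(C)=C | intermediate
16 | 3α-angeloyloxy-8β-(triethylsilyloxy)eremophil-11-en-9β-ol | C[C@H]1[C@H](OC(=O)/C(C)=C\C)CC[C@@H]2[C@@H](O)[C@@H](O[Si](CC)(CC)CC)[C@H](C[C@]12C)C(C)=C | intermediate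
17 | 3α-angeloyloxy-9β-senecioyloxy-8β-(triethylsilyloxy)eremophil-11-ene | C[C@H]1[C@H](OC(=O)/C(C)=C\C)CC[C@@H]2[C@@H](OC(=O)C=C(C)C)[C@@H](O[Si](CC)(CC)CC)[C@H](C[C@]12C)C(C)=C | intermediate
18 | 3α-angeloyloxy-9β-senecioyloxyeremophil-11-en-8β-ol | C[C@H]1[C@H](OC(=O)/C(C)=C\C)CC[C@@H]2[C@@H](OC(=O)C=C(C)C)[C@@H](O)[C@H](C[C@]12C)C(C)=C | intermediate
19 | 3α-angeloyloxy-9β-senecioyloxyeremophil-11-en-8-one (CNP0375730.2) | C=C(C)[C@H]1C[C@@]2(C)[C@H](CC[C@@H](OC(=O)/C(C)=C\C)[C@@H]2C)[C@@H](OC(=O)C=C(C)C)C1=O | target

**Step count**
Total: 13 steps. Longest linear sequence: 12 steps (steps 1 and 3–13, from 1).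

**Steps most likely to fail**

Step 3. The silylated cyclopropyl enone may open at C8–C11 or aromatise instead of reacting at its hindered β-carbon, the diene may be protodesilylated or oligomerised, or the reaction may stop after the first C–C bond. The fallback activates the dienophile with a removable ester so that a mild Lewis acid suffices; it sets out from 2 and returns at 7. α-Iodination of 2 (I2, pyridine) should give 4-iodocar-3-en-5-one F1. Palladium-catalysed methoxycarbonylation (CO, MeOH, Et3N) should then give the enone ester F2, a doubly activated dienophile of the 2-alkoxycarbonylcyclohexenone class. Its ZnCl2-mediated Diels–Alder reaction with 4, again anti to the cyclopropane, should give the angular ester cycloadduct F3. Dilute HF in MeCN should give the keto ester F4. Krapcho demethoxycarbonylation (LiCl, wet DMSO, 140 °C), followed by the carbonate treatment of step 4, should give 7.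

Step 6. Proton loss may occur from C7 instead of a methyl group, giving the isopropylidene isomer and then conjugation with the C9 ketone; the γ-chloro ketone may also enolise on the support and close back to the cyclopropane, or the opening with HCl may be incomplete. The fallback opens the ring by silyl transfer so that the ketone stays masked during the elimination; it sets out from 8 and returns at 10. Iodotrimethylsilane with hexamethyldisilazane (CH2Cl2, −78 → −20 °C) should silylate the C3 hydroxyl and open the cyclopropyl ketone to the 11-iodo C8=C9 bis-silyl compound F5. DBU should then remove HI at a methyl group to give the isopropenyl bis-silyl compound F6, with no ring re-closure possible because there is no free enolate. Citric acid in MeOH should release 10.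

Step 5. Equilibration may be slow, leaving the axial 3β-alcohol from kinetic hydride delivery on the α face; the C9 ketone may be reduced as well, or the hot aluminium alkoxide may start retro-Michael cleavage of the 1,5-diketone. The fallback sets C3 by kinetic reduction and inversion; it sets out from 7 and returns at 8. L-Selectride (THF, −78 °C) should attack the C3 ketone from the α face, leaving the shielded C9 ketone, to give the axial 3β-alcohol F7. Mitsunobu inversion (4-nitrobenzoic acid, PPh3, DIAD) should give the 3α-(4-nitrobenzoate) F8. Methanolysis (K2CO3, MeOH) should give 8.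

**Further compounds**
F1 | step 3 | 4-iodocar-3-en-5-one (C10 iodide in eremophilane numbering) | CC1=C(I)C(=O)[C@@H]2[C@H](C1)C2(C)C
F2 | step 3 | methyl car-3-en-5-one-4-carboxylate | CC1=C(C(=O)OC)C(=O)[C@@H]2[C@H](C1)C2(C)C
F3 | step 3 | 10β-methoxycarbonyl-3-(tert-butyldimethylsilyloxy)-8,11-cycloeremophil-2-en-9-one | C[C@@H]1C(O[Si](C)(C)C(C)(C)C)=CC[C@]2(C(=O)OC)C(=O)[C@@H]3[C@H](C[C@]12C)C3(C)C
F4 | step 3 | 10β-methoxycarbonyl-8,11-cycloeremophilane-3,9-dione | C[C@@H]1C(=O)CC[C@]2(C(=O)OC)C(=O)[C@@H]3[C@H](C[C@]12C)C3(C)C
F5 | step 6 | 11-iodo-3α,9-bis(trimethylsilyloxy)eremophil-8-ene | C[C@H]1[C@H](O[Si](C)(C)C)CC[C@@H]2C(O[Si](C)(C)C)=C[C@H](C[C@]12C)C(C)(C)I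
F6 | step 6 | 3α,9-bis(trimethylsilyloxy)eremophila-8,11-diene | C[C@H]1[C@H](O[Si](C)(C)C)CC[C@@H]2C(O[Si](C)(C)C)=C[C@H](C[C@]12C)C(C)=C
F7 | step 5 | 3β-hydroxy-8,11-cycloeremophilan-9-one | C[C@H]1[C@@H](O)CC[C@@H]2C(=O)[C@@H]3[C@H](C[C@]12C)C3(C)C
F8 | step 5 | 3α-(4-nitrobenzoyloxy)-8,11-cycloeremophilan-9-one | C[C@H]1[C@H](OC(=O)c4ccc(cc4)[N+](=O)[O-])CC[C@@H]2C(=O)[C@@H]3[C@H](C[C@]12C)C3(C)C
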